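**Plan**

- Numbering runs from C1 (alkyne CH) to C15 (ethyl CH3), with the ring oxygen between C9 and C13. The retrosynthesis first cuts the three carbon–halogen bonds (C6–Cl, C10–Cl, C12–Br, each back to the epimeric alcohol), then C2–C3 (Sonogashira), C3=C4 (Takai) and C6–C7 (alkoxyallylboration of a C7 aldehyde).
- The oxane is opened at C9–C10. C9 carries an equatorial CH2 arm ending in oxidised C7 and C10 carries a heteroatom, which is the pattern left when a C10 ketyl adds to C9 of a C13–O–C9=C8–C7 β-alkoxyacrylate. The last cuts are O13–C9 (oxa-Michael addition to ethyl propiolate) and C12–C13 (alkoxyallylboration of propanal).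
- Forward: C10–C15 chain (O12 as MOM ether), acrylate on O13, C10 aldehyde, closure of the only ring, bromide at C12, side chain grown C7 → C6–C4 (O6 as MEM ether) → C3 → C2/C1, both chlorides in the last step.
- Stereochemistry: C12/C13 and C6/C7 come from two reagent-controlled (Z)-γ-alkoxyallylborations. C9 and C10 come from the chair transition state of the ring closure, relayed from C13. The three halides arise by SN2 inversion, and the E alkene from the Takai reaction.
- Halogen order: an axial oxygen at C12 is syn-axial to the path of a nucleophile at C10, so C12 is inverted to the equatorial bromide before C10 is substituted.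

Key step: step 6

Remark: Ipc is the isopinocampheyl group from (−)-α-pinene, so (+)-Ipc2BOMe is methoxybis[(1S,2R,3S,5S)-2,6,6-trimethylbicyclo[3.1.1]heptan-3-yl]borane. This antipode is taken to deliver the allyl unit to the Re face of unbranched aldehydes.

**Route**

Step 1
Reactants: 1 prop-2-en-1-ol
Product: 2 3-(methoxymethoxy)prop-1-ene
Conditions: MOMCl, i-Pr2NEt, CH2Cl2, 0 °C to rt
Reagents that add atoms: chloromethyl methyl ether, COCCl
Why: Williamson-type O-alkylation (MOM protection) of the primary alcohol with the reactive α-chloro ether under amine base is routine and creates no stereocentre.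

Step 2
Reactants: 2 3-(methoxymethoxy)prop-1-ene; 3 propanal
Product: 6 (3S,4S)-4-(methoxymethoxy)hex-5-en-3-ol, via (Z)-MOM-oxyallylborane 4 (not isolated), via borinate 5 (not isolated)
Conditions: s-BuLi, THF, −78 °C; (+)-Ipc2BOMe; BF3·OEt2; 3, −78 °C; NaOH, H2O2, 0 °C to rt
Reagents that add atoms: none
Why: Brown asymmetric alkoxyallylboration, in which the (Z)-γ-alkoxyallylborane reacts through a closed six-membered chair (Zimmerman–Traxler) transition state, the Z geometry giving the syn C12/C13 relation and the isopinocampheyl groups directing attack to the Re face of propanal, so that C13 (S) and C12 (S) are both set by the reagent.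

Step 3
Reactants: 6 (3S,4S)-4-(methoxymethoxy)hex-5-en-3-ol; 7 ethyl propiolate
Product: 8 ethyl (E)-3-{[(3S,4S)-4-(methoxymethoxy)hex-5-en-3-yl]oxy}prop-2-enoate
Conditions: N-methylmorpholine, CH2Cl2, rt
Reagents that add atoms: none
Why: Amine-catalysed oxa-Michael (conjugate) addition of the secondary alcohol to the ynoate should give the E β-alkoxyacrylate and does not touch C12 or C13.

Step 4
Reactants: 8 ethyl (E)-3-{[(3S,4S)-4-(methoxymethoxy)hex-5-en-3-yl]oxy}prop-2-enoate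
Product: 10 ethyl (E)-3-{[(3S,4S)-6-hydroxy-4-(methoxymethoxy)hexan-3-yl]oxy}prop-2-enoate, via alkylborane 9 (not isolated)
Conditions: 9-BBN, THF, 0 °C to rt; NaBO3·4H2O, THF/H2O, rt
Reagents that add atoms: sodium perborate (NaBO3·4H2O, oxygen source), [Na+].[Na+].O[B-]1(O)OO[B-](O)(O)OO1
Why: Anti-Markovnikov hydroboration–oxidation, in which the hindered dialkylborane should add only to the terminal vinyl group because the disubstituted push–pull acrylate is far less reactive, and perborate oxidises the C–B bond without hydrolysing the ester.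

Step 5
Reactants: 10 ethyl (E)-3-{[(3S,4S)-6-hydroxy-4-(methoxymethoxy)hexan-3-yl]oxy}prop-2-enoate
Product: 11 ethyl (E)-3-{[(3S,4S)-4-(methoxymethoxy)-6-oxohexan-3-yl]oxy}prop-2-enoate
Conditions: Dess–Martin periodinane, NaHCO3, CH2Cl2, 0 °C to rt
Reagents that add atoms: none
Why: Dess–Martin oxidation converts the primary alcohol to the C10 aldehyde under buffered, non-basic conditions, so the β-alkoxy aldehyde should neither eliminate nor epimerise.

Step 6
Reactants: 11 ethyl (E)-3-{[(3S,4S)-4-(methoxymethoxy)-6-oxohexan-3-yl]oxy}prop-2-enoate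
Product: 12 ethyl 2-[(2R,3S,5S,6S)-6-ethyl-3-hydroxy-5-(methoxymethoxy)oxan-2-yl]acetate
Conditions: SmI2 (3 equiv), MeOH (3 equiv), THF, 0 °C
Reagents that add atoms: none
Why: SmI2 reduces the C10 aldehyde to a ketyl bound to trivalent samarium, which adds to C9, the β-carbon of the E β-alkoxyacrylate; the α-ester radical is then reduced to the samarium enolate and protonated by methanol. The closest known reaction type is the SmI2-mediated reductive ketyl–olefin cyclisation of aldehydes onto β-alkoxyacrylates, which gives 2,6-cis-2,3-trans oxan-3-ols. The single ring (O, C9, C10, C11, C12, C13) closes in the 6-exo-trig mode. C9 (R) is controlled by C13: in the chair transition state the C13 ethyl and the acrylate are both equatorial, which places the C9 arm cis to the ethyl group, while the C12 OMOM group is axial, where it meets only one axial hydrogen and the ring-oxygen lone pair. C10 (S) is controlled by the ketyl oxygen taking the equatorial position, anti to the C9–O bond and bridged by samarium to the ester carbonyl, so the hydroxyl should end trans to the C9 arm. The step needs the cis-2,6 and trans-2,3 relations and no reduction elsewhere; the E acrylate, the larger equatorial preference of an alkyl group next to the ring oxygen compared with an alkoxy group at C12, and the absence of any other reducible function secure this.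

Step 7
Reactants: 12 ethyl 2-[(2R,3S,5S,6S)-6-ethyl-3-hydroxy-5-(methoxymethoxy)oxan-2-yl]acetate
Product: 13 ethyl 2-[(2R,3S,5S,6S)-3-[(tert-butyldimethylsilyl)oxy]-6-ethyl-5-(methoxymethoxy)oxan-2-yl]acetate
Conditions: TBSOTf, 2,6-lutidine, CH2Cl2, −78 °C
Reagents that add atoms: tert-butyldimethylsilyl trifluoromethanesulfonate, CC(C)(C)[Si](C)(C)OS(=O)(=O)C(F)(F)F
Why: Silyl ether formation masks the equatorial C10 hydroxyl with retention, which is needed because C10 can be substituted only after C12 has been inverted.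

Step 8
Reactants: 13 ethyl 2-[(2R,3S,5S,6S)-3-[(tert-butyldimethylsilyl)oxy]-6-ethyl-5-(methoxymethoxy)oxan-2-yl]acetate
Product: 14 ethyl 2-[(2R,3S,5S,6S)-3-[(tert-butyldimethylsilyl)oxy]-6-ethyl-5-hydroxyoxan-2-yl]acetate
Conditions: ZnBr2, n-PrSH, CH2Cl2, 0 °C, short contact time
Reagents that add atoms: none
Why: Lewis acid–thiol cleavage of the acetal-type MOM ether (the thiol traps the methoxymethyl cation) is fast at 0 °C, proceeds with retention at C12 and should spare the silyl ether and the ester.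

Step 9
Reactants: 14 ethyl 2-[(2R,3S,5S,6S)-3-[(tert-butyldimethylsilyl)oxy]-6-ethyl-5-hydroxyoxan-2-yl]acetate
Product: 15 ethyl 2-[(2R,3S,5R,6S)-5-bromo-3-[(tert-butyldimethylsilyl)oxy]-6-ethyloxan-2-yl]acetate
Conditions: CBr4, P(n-C8H17)3, toluene, 70 °C
Reagents that add atoms: carbon tetrabromide, BrC(Br)(Br)Br
Why: Appel bromination, in which the axial alkoxyphosphonium at C12 is displaced by bromide from the unhindered opposite face in an SN2 reaction, so the bromide should emerge equatorial and trans to the C13 ethyl (12R).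

Step 10
Reactants: 15 ethyl 2-[(2R,3S,5R,6S)-5-bromo-3-[(tert-butyldimethylsilyl)oxy]-6-ethyloxan-2-yl]acetate
Product: 16 2-[(2R,3S,5R,6S)-5-bromo-3-[(tert-butyldimethylsilyl)oxy]-6-ethyloxan-2-yl]acetaldehyde
Conditions: i-Bu2AlH, CH2Cl2, −78 °C; MeOH, aq. KNaC4H4O6
Reagents that add atoms: none
Why: Partial reduction of the ester with i-Bu2AlH at −78 °C stops at the aluminium hemiacetal, which gives the C7 aldehyde on work-up while bromide and silyl ether stay untouched.

Step 11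
Reactants: 1 prop-2-en-1-ol
Product: 17 3-[(2-methoxyethoxy)methoxy]prop-1-ene
Conditions: MEMCl, i-Pr2NEt, CH2Cl2, 0 °C to rt
Reagents that add atoms: 2-methoxyethoxymethyl chloride, COCCOCCl
Why: O-Alkylation (MEM protection) of the primary alcohol with the α-chloro ether under amine base gives the allyl ether needed for the second alkoxyallylboration, its chelating acetal being chosen for a late ZnBr2 cleavage; no stereocentre is formed.

Step 12
Reactants: 16 2-[(2R,3S,5R,6S)-5-bromo-3-[(tert-butyldimethylsilyl)oxy]-6-ethyloxan-2-yl]acetaldehyde; 17 3-[(2-methoxyethoxy)methoxy]prop-1-ene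
Product: 20 (2S,3S)-1-[(2R,3S,5R,6S)-5-bromo-3-[(tert-butyldimethylsilyl)oxy]-6-ethyloxan-2-yl]-3-[(2-methoxyethoxy)methoxy]pent-4-en-2-ol, via (Z)-MEM-oxyallylborane 18 (not isolated), via borinate 19 (not isolated)
Conditions: 17, s-BuLi, THF, −78 °C; (+)-Ipc2BOMe; BF3·OEt2; 16, −78 °C; NaOH, H2O2, 0 °C
Reagents that add atoms: none
Why: Brown asymmetric alkoxyallylboration, in which the (Z)-γ-alkoxyallylborane made from the MEM ether attacks the Re face of the unbranched aldehyde through the chair transition state, overriding the weak 1,3-bias of C9, and should give C7 (S) with the syn C6 (S) ether.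

Step 13
Reactants: 20 (2S,3S)-1-[(2R,3S,5R,6S)-5-bromo-3-[(tert-butyldimethylsilyl)oxy]-6-ethyloxan-2-yl]-3-[(2-methoxyethoxy)methoxy]pent-4-en-2-ol
Product: 21 (2S,3S)-1-[(2R,3S,5R,6S)-5-bromo-3-[(tert-butyldimethylsilyl)oxy]-6-ethyloxan-2-yl]-3-[(2-methoxyethoxy)methoxy]pent-4-en-2-yl acetate
Conditions: Ac2O, pyridine, DMAP (cat.), CH2Cl2, rt
Reagents that add atoms: acetic anhydride, CC(=O)OC(C)=O
Why: DMAP-catalysed acylation of the secondary C7 hydroxyl installs the acetate of the target with retention.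

Step 14
Reactants: 21 (2S,3S)-1-[(2R,3S,5R,6S)-5-bromo-3-[(tert-butyldimethylsilyl)oxy]-6-ethyloxan-2-yl]-3-[(2-methoxyethoxy)methoxy]pent-4-en-2-yl acetate
Product: 23 (2S,3S)-1-[(2R,3S,5R,6S)-5-bromo-3-[(tert-butyldimethylsilyl)oxy]-6-ethyloxan-2-yl]-5-hydroxy-3-[(2-methoxyethoxy)methoxy]pentan-2-yl acetate, via alkylborane 22 (not isolated)
Conditions: 9-BBN, THF, 0 °C to rt; NaBO3·4H2O, THF/H2O, rt
Reagents that add atoms: sodium perborate (NaBO3·4H2O, oxygen source), [Na+].[Na+].O[B-]1(O)OO[B-](O)(O)OO1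
Why: Anti-Markovnikov hydroboration–oxidation of the terminal alkene with 9-BBN places oxygen on C4, and the mild perborate oxidation should leave acetate, bromide and silyl ether intact.

Step 15
Reactants: 23 (2S,3S)-1-[(2R,3S,5R,6S)-5-bromo-3-[(tert-butyldimethylsilyl)oxy]-6-ethyloxan-2-yl]-5-hydroxy-3-[(2-methoxyethoxy)methoxy]pentan-2-yl acetate
Product: 24 (2S,3S)-1-[(2R,3S,5R,6S)-5-bromo-3-[(tert-butyldimethylsilyl)oxy]-6-ethyloxan-2-yl]-3-[(2-methoxyethoxy)methoxy]-5-oxopentan-2-yl acetate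
Conditions: Dess–Martin periodinane, NaHCO3, CH2Cl2, 0 °C to rt
Reagents that add atoms: none
Why: Dess–Martin oxidation gives the C4 aldehyde under buffered conditions that should not eliminate the β-alkoxy group at C6.

Step 16
Reactants: 24 (2S,3S)-1-[(2R,3S,5R,6S)-5-bromo-3-[(tert-butyldimethylsilyl)oxy]-6-ethyloxan-2-yl]-3-[(2-methoxyethoxy)methoxy]-5-oxopentan-2-yl acetate
Product: 25 (2S,3S,5E)-1-[(2R,3S,5R,6S)-5-bromo-3-[(tert-butyldimethylsilyl)oxy]-6-ethyloxan-2-yl]-6-iodo-3-[(2-methoxyethoxy)methoxy]hex-5-en-2-yl acetate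
Conditions: CrCl2, CHI3, THF/1,4-dioxane, 0 °C to rt
Reagents that add atoms: iodoform, IC(I)I
Why: Takai olefination, in which the gem-dichromium carbenoid from CHI3 and CrCl2 adds to the aldehyde and the β-oxido chromium intermediate eliminates to the E iodoalkene, the unactivated secondary bromide being inert to divalent chromium in THF.

Step 17
Reactants: 25 (2S,3S,5E)-1-[(2R,3S,5R,6S)-5-bromo-3-[(tert-butyldimethylsilyl)oxy]-6-ethyloxan-2-yl]-6-iodo-3-[(2-methoxyethoxy)methoxy]hex-5-en-2-yl acetate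
Product: 26 (2S,3S,5E)-1-[(2R,3S,5R,6S)-5-bromo-3-[(tert-butyldimethylsilyl)oxy]-6-ethyloxan-2-yl]-3-[(2-methoxyethoxy)methoxy]-8-(trimethylsilyl)oct-5-en-7-yn-2-yl acetate
Conditions: HC≡CSiMe3, Pd(PPh3)4 (cat.), CuI (cat.), i-Pr2NH, THF, rt
Reagents that add atoms: ethynyltrimethylsilane, C#C[Si](C)(C)C
Why: Sonogashira coupling of the alkenyl iodide (oxidative addition to zerovalent palladium, transmetalation from the copper acetylide, reductive elimination) proceeds with retention of the E geometry and should not touch the alkyl bromide.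

Step 18
Reactants: 26 (2S,3S,5E)-1-[(2R,3S,5R,6S)-5-bromo-3-[(tert-butyldimethylsilyl)oxy]-6-ethyloxan-2-yl]-3-[(2-methoxyethoxy)methoxy]-8-(trimethylsilyl)oct-5-en-7-yn-2-yl acetate
Product: 27 (2S,3S,5E)-1-[(2R,3S,5R,6S)-5-bromo-6-ethyl-3-hydroxyoxan-2-yl]-3-[(2-methoxyethoxy)methoxy]oct-5-en-7-yn-2-yl acetate
Conditions: Bu4NF, AcOH, THF, 0 °C to rt
Reagents that add atoms: none
Why: Fluoride-mediated desilylation cleaves the alkynyl C–Si bond and the C10 silyl ether in one operation, with acetic acid buffering to protect the acetate.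

Step 19
Reactants: 27 (2S,3S,5E)-1-[(2R,3S,5R,6S)-5-bromo-6-ethyl-3-hydroxyoxan-2-yl]-3-[(2-methoxyethoxy)methoxy]oct-5-en-7-yn-2-yl acetate
Product: 28 (2S,3S,5E)-1-[(2R,3S,5R,6S)-5-bromo-6-ethyl-3-hydroxyoxan-2-yl]-3-hydroxyoct-5-en-7-yn-2-yl acetate
Conditions: ZnBr2, n-PrSH, CH2Cl2, 0 °C to rt
Reagents that add atoms: none
Why: Lewis acid-mediated MEM ether cleavage, in which ZnBr2 is chelated by the acetal oxygens and the thiol traps the alkoxymethyl cation, frees the C6 hydroxyl with retention under non-basic conditions that should not induce acetyl migration from O7.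

Step 20
Reactants: 28 (2S,3S,5E)-1-[(2R,3S,5R,6S)-5-bromo-6-ethyl-3-hydroxyoxan-2-yl]-3-hydroxyoct-5-en-7-yn-2-yl acetate
Product: 29 (2S,3R,5E)-1-[(2R,3R,5R,6S)-5-bromo-3-chloro-6-ethyloxan-2-yl]-3-chlorooct-5-en-7-yn-2-yl acetate
Conditions: CCl4, P(n-C8H17)3, toluene, 80 °C
Reagents that add atoms: carbon tetrachloride, ClC(Cl)(Cl)Cl
Why: Twofold Appel chlorination, in which both alkoxyphosphonium ions are displaced by chloride with SN2 inversion, turning C6 (S) into C6 (R) and the equatorial C10 hydroxyl into the axial chloride (10R), which is feasible now that C12 carries only an axial hydrogen.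

**Compound list**

1 | prop-2-en-1-ol | C=CCO | starting material
2 | 3-(methoxymethoxy)prop-1-ene | C=CCOCOC | intermediate
3 | propanal | CCC=O | starting material
4 | [(Z)-3-(methoxymethoxy)prop-2-en-1-yl]bis[(1S,2R,3S,5S)-2,6,6-trimethylbicyclo[3.1.1]heptan-3-yl]borane | COCO/C=C\CB([C@@H]1[C@@H](C)[C@@H]2C[C@H](C1)C2(C)C)[C@@H]1[C@@H](C)[C@@H]2C[C@H](C1)C2(C)C | intermediate (not isolated)
5 | (3S,4S)-4-(methoxymethoxy)hex-5-en-3-yl bis[(1S,2R,3S,5S)-2,6,6-trimethylbicyclo[3.1.1]heptan-3-yl]borinate | C=C[C@H](OCOC)[C@H](CC)OB([C@@H]1[C@@H](C)[C@@H]2C[C@H](C1)C2(C)C)[C@@H]1[C@@H](C)[C@@H]2C[C@H](C1)C2(C)C | intermediate (not isolated)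
6 | (3S,4S)-4-(methoxymethoxy)hex-5-en-3-ol | C=C[C@H](OCOC)[C@H](CC)O | intermediate
7 | ethyl propiolate | C#CC(=O)OCC | starting material
8 | ethyl (E)-3-{[(3S,4S)-4-(methoxymethoxy)hex-5-en-3-yl]oxy}prop-2-enoate | C=C[C@H](OCOC)[C@H](CC)O/C=C/C(=O)OCC | intermediate
9 | ethyl (E)-3-{[(3S,4S)-6-(9-borabicyclo[3.3.1]nonan-9-yl)-4-(methoxymethoxy)hexan-3-yl]oxy}prop-2-enoate | B1(C2CCCC1CCC2)CC[C@H](OCOC)[C@H](CC)O/C=C/C(=O)OCC | intermediate (not isolated)
10 | ethyl (E)-3-{[(3S,4S)-6-hydroxy-4-(methoxymethoxy)hexan-3-yl]oxy}prop-2-enoate | OCC[C@H](OCOC)[C@H](CC)O/C=C/C(=O)OCC | intermediate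
11 | ethyl (E)-3-{[(3S,4S)-4-(methoxymethoxy)-6-oxohexan-3-yl]oxy}prop-2-enoate | O=CC[C@H](OCOC)[C@H](CC)O/C=C/C(=O)OCC | intermediate
12 | ethyl 2-[(2R,3S,5S,6S)-6-ethyl-3-hydroxy-5-(methoxymethoxy)oxan-2-yl]acetate | CCOC(=O)C[C@H]1O[C@@H](CC)[C@@H](OCOC)C[C@@H]1O | intermediate
13 | ethyl 2-[(2R,3S,5S,6S)-3-[(tert-butyldimethylsilyl)oxy]-6-ethyl-5-(methoxymethoxy)oxan-2-yl]acetate | CCOC(=O)C[C@H]1O[C@@H](CC)[C@@H](OCOC)C[C@@H]1O[Si](C)(C)C(C)(C)C | intermediate
14 | ethyl 2-[(2R,3S,5S,6S)-3-[(tert-butyldimethylsilyl)oxy]-6-ethyl-5-hydroxyoxan-2-yl]acetate | CCOC(=O)C[C@H]1O[C@@H](CC)[C@@H](O)C[C@@H]1O[Si](C)(C)C(C)(C)C | intermediate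
15 | ethyl 2-[(2R,3S,5R,6S)-5-bromo-3-[(tert-butyldimethylsilyl)oxy]-6-ethyloxan-2-yl]acetate | CCOC(=O)C[C@H]1O[C@@H](CC)[C@H](Br)C[C@@H]1O[Si](C)(C)C(C)(C)C | intermediate
16 | 2-[(2R,3S,5R,6S)-5-bromo-3-[(tert-butyldimethylsilyl)oxy]-6-ethyloxan-2-yl]acetaldehyde | O=CC[C@H]1O[C@@H](CC)[C@H](Br)C[C@@H]1O[Si](C)(C)C(C)(C)C | intermediate
17 | 3-[(2-methoxyethoxy)methoxy]prop-1-ene | C=CCOCOCCOC | intermediate
18 | [(Z)-3-[(2-methoxyethoxy)methoxy]prop-2-en-1-yl]bis[(1S,2R,3S,5S)-2,6,6-trimethylbicyclo[3.1.1]heptan-3-yl]borane | COCCOCO/C=C\CB([C@@H]1[C@@H](C)[C@@H]2C[C@H](C1)C2(C)C)[C@@H]1[C@@H](C)[C@@H]2C[C@H](C1)C2(C)C | intermediate (not isolated)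
19 | (2S,3S)-1-[(2R,3S,5R,6S)-5-bromo-3-[(tert-butyldimethylsilyl)oxy]-6-ethyloxan-2-yl]-3-[(2-methoxyethoxy)methoxy]pent-4-en-2-yl bis[(1S,2R,3S,5S)-2,6,6-trimethylbicyclo[3.1.1]heptan-3-yl]borinate | C=C[C@H](OCOCCOC)[C@H](C[C@H]1O[C@@H](CC)[C@H](Br)C[C@@H]1O[Si](C)(C)C(C)(C)C)OB([C@@H]1[C@@H](C)[C@@H]2C[C@H](C1)C2(C)C)[C@@H]1[C@@H](C)[C@@H]2C[C@H](C1)C2(C)C | intermediate (not isolated)
20 | (2S,3S)-1-[(2R,3S,5R,6S)-5-bromo-3-[(tert-butyldimethylsilyl)oxy]-6-ethyloxan-2-yl]-3-[(2-methoxyethoxy)methoxy]pent-4-en-2-ol | C=C[C@H](OCOCCOC)[C@H](C[C@H]1O[C@@H](CC)[C@H](Br)C[C@@H]1O[Si](C)(C)C(C)(C)C)O | intermediate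
21 | (2S,3S)-1-[(2R,3S,5R,6S)-5-bromo-3-[(tert-butyldimethylsilyl)oxy]-6-ethyloxan-2-yl]-3-[(2-methoxyethoxy)methoxy]pent-4-en-2-yl acetate | C=C[C@H](OCOCCOC)[C@H](C[C@H]1O[C@@H](CC)[C@H](Br)C[C@@H]1O[Si](C)(C)C(C)(C)C)OC(C)=O | intermediate
22 | (2S,3S)-5-(9-borabicyclo[3.3.1]nonan-9-yl)-1-[(2R,3S,5R,6S)-5-bromo-3-[(tert-butyldimethylsilyl)oxy]-6-ethyloxan-2-yl]-3-[(2-methoxyethoxy)methoxy]pentan-2-yl acetate | B1(C2CCCC1CCC2)CC[C@H](OCOCCOC)[C@H](C[C@H]1O[C@@H](CC)[C@H](Br)C[C@@H]1O[Si](C)(C)C(C)(C)C)OC(C)=O | intermediate (not isolated)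
23 | (2S,3S)-1-[(2R,3S,5R,6S)-5-bromo-3-[(tert-butyldimethylsilyl)oxy]-6-ethyloxan-2-yl]-5-hydroxy-3-[(2-methoxyethoxy)methoxy]pentan-2-yl acetate | OCC[C@H](OCOCCOC)[C@H](C[C@H]1O[C@@H](CC)[C@H](Br)C[C@@H]1O[Si](C)(C)C(C)(C)C)OC(C)=O | intermediate
24 | (2S,3S)-1-[(2R,3S,5R,6S)-5-bromo-3-[(tert-butyldimethylsilyl)oxy]-6-ethyloxan-2-yl]-3-[(2-methoxyethoxy)methoxy]-5-oxopentan-2-yl acetate | O=CC[C@H](OCOCCOC)[C@H](C[C@H]1O[C@@H](CC)[C@H](Br)C[C@@H]1O[Si](C)(C)C(C)(C)C)OC(C)=O | intermediate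
25 | (2S,3S,5E)-1-[(2R,3S,5R,6S)-5-bromo-3-[(tert-butyldimethylsilyl)oxy]-6-ethyloxan-2-yl]-6-iodo-3-[(2-methoxyethoxy)methoxy]hex-5-en-2-yl acetate | I/C=C/C[C@H](OCOCCOC)[C@H](C[C@H]1O[C@@H](CC)[C@H](Br)C[C@@H]1O[Si](C)(C)C(C)(C)C)OC(C)=O | intermediate
26 | (2S,3S,5E)-1-[(2R,3S,5R,6S)-5-bromo-3-[(tert-butyldimethylsilyl)oxy]-6-ethyloxan-2-yl]-3-[(2-methoxyethoxy)methoxy]-8-(trimethylsilyl)oct-5-en-7-yn-2-yl acetate | C[Si](C)(C)C#C/C=C/C[C@H](OCOCCOC)[C@H](C[C@H]1O[C@@H](CC)[C@H](Br)C[C@@H]1O[Si](C)(C)C(C)(C)C)OC(C)=O | intermediate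
27 | (2S,3S,5E)-1-[(2R,3S,5R,6S)-5-bromo-6-ethyl-3-hydroxyoxan-2-yl]-3-[(2-methoxyethoxy)methoxy]oct-5-en-7-yn-2-yl acetate | C#C/C=C/C[C@H](OCOCCOC)[C@H](C[C@H]1O[C@@H](CC)[C@H](Br)C[C@@H]1O)OC(C)=O | intermediate
28 | (2S,3S,5E)-1-[(2R,3S,5R,6S)-5-bromo-6-ethyl-3-hydroxyoxan-2-yl]-3-hydroxyoct-5-en-7-yn-2-yl acetate | C#C/C=C/C[C@H](O)[C@H](C[C@H]1O[C@@H](CC)[C@H](Br)C[C@@H]1O)OC(C)=O | intermediate
29 | (2S,3R,5E)-1-[(2R,3R,5R,6S)-5-bromo-3-chloro-6-ethyloxan-2-yl]-3-chlorooct-5-en-7-yn-2-yl acetate | C#C/C=C/C[C@@H](Cl)[C@H](C[C@H]1O[C@@H](CC)[C@H](Br)C[C@H]1Cl)OC(C)=O | target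

**Step count and risks**

Total: 20 steps. Longest linear sequence: 19 steps (steps 1 to 10 and 12 to 20, from 1 to 29). Step 11 prepares the second allyl ether 17 from 1 for use in step 12.

Steps most likely to fail:

1. Step 20. The C7 acetate may take part in the departure of the C6 phosphonium group (acetoxonium formation, leading to retention or acetyl shift). E2 loss towards the conjugated dienyne may compete. Axial attack at the ring carbinol is slow and forces a temperature that the acyclic site may not tolerate. Fallback: the two substitutions are separated and the acyclic one is run through a discrete sulfonate. Setting out from 27, the ring hydroxyl alone is chlorinated (CCl4, P(n-C8H17)3, toluene, 80 °C) while O6 still carries its MEM group, giving the C10 chloride F1. ZnBr2/n-PrSH then frees O6 to give the C6 alcohol F2. ClCH2SO2Cl and pyridine at 0 °C convert it into the C6 chloromethanesulfonate F3. Displacement with excess LiCl in DMF at rt, where direct SN2 should outrun participation, returns to the route at 29.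

2. Step 9. The axial alkoxyphosphonium at C12 has two anti-periplanar axial hydrogens, so E2 elimination to the dihydropyran may compete with substitution at 70 °C. Fallback: from 14, ClCH2SO2Cl and pyridine give the C12 chloromethanesulfonate F4. This highly reactive leaving group is displaced by LiBr in DMF at or slightly above rt with inversion, coming back to the route at 15.

3. Step 16. The iodo-olefination may lose E-selectivity, and excess CrCl2 may reduce part of the aldehyde. Fallback: from 24, the stannyl variant of the chromium olefination (Bu3SnCHBr2, CrCl2, LiI, DMF/THF) should give the E alkenylstannane F5 with higher geometric purity. Iododestannylation with I2 in CH2Cl2 at 0 °C proceeds with retention and rejoins the route at 25.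

**Further compounds**

F1 | step 20 | (2S,3S,5E)-1-[(2R,3R,5R,6S)-5-bromo-3-chloro-6-ethyloxan-2-yl]-3-[(2-methoxyethoxy)methoxy]oct-5-en-7-yn-2-yl acetate | C#C/C=C/C[C@H](OCOCCOC)[C@H](C[C@H]1O[C@@H](CC)[C@H](Br)C[C@H]1Cl)OC(C)=O
F2 | step 20 | (2S,3S,5E)-1-[(2R,3R,5R,6S)-5-bromo-3-chloro-6-ethyloxan-2-yl]-3-hydroxyoct-5-en-7-yn-2-yl acetate | C#C/C=C/C[C@H](O)[C@H](C[C@H]1O[C@@H](CC)[C@H](Br)C[C@H]1Cl)OC(C)=O
F3 | step 20 | (2S,3S,5E)-2-acetoxy-1-[(2R,3R,5R,6S)-5-bromo-3-chloro-6-ethyloxan-2-yl]oct-5-en-7-yn-3-yl chloromethanesulfonate | C#C/C=C/C[C@H](OS(=O)(=O)CCl)[C@H](C[C@H]1O[C@@H](CC)[C@H](Br)C[C@H]1Cl)OC(C)=O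
F4 | step 9 | ethyl 2-[(2R,3S,5S,6S)-3-[(tert-butyldimethylsilyl)oxy]-5-{[(chloromethyl)sulfonyl]oxy}-6-ethyloxan-2-yl]acetate | CCOC(=O)C[C@H]1O[C@@H](CC)[C@@H](OS(=O)(=O)CCl)C[C@@H]1O[Si](C)(C)C(C)(C)C
F5 | step 16 | (2S,3S,5E)-1-[(2R,3S,5R,6S)-5-bromo-3-[(tert-butyldimethylsilyl)oxy]-6-ethyloxan-2-yl]-3-[(2-methoxyethoxy)methoxy]-6-(tributylstannyl)hex-5-en-2-yl acetate | CCCC[Sn](CCCC)(CCCC)/C=C/C[C@H](OCOCCOC)[C@H](C[C@H]1O[C@@H](CC)[C@H](Br)C[C@@H]1O[Si](C)(C)C(C)(C)C)OC(C)=O
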